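The depside is cut at its aryl ester into benzyl olivetolate (ring B) and 2,4-dimethoxy-6-propylbenzoic acid (ring A). Ring A has its C1 carboxyl carbon wedged between the C2 methoxy and the C6 propyl group. This is the arrangement an aryne leaves after taking up an alkyl nucleophile at one end of its triple bond and an electrophile at the other. One flask therefore converts symmetrical 1-fluoro-3,5-dimethoxybenzene, propylmagnesium chloride and carbon dioxide into the complete acid, forming the C6–propyl and C1–carboxyl bonds. Esterification onto the free C4 phenol of ring B, methylation of the chelated C2 phenol and hydrogenolysis complete the synthesis.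

Key step: step 1

Remark: olivetolic acid (2,4-dihydroxy-6-pentylbenzoic acid) is assumed to be bought as a catalogue compound, so ring B enters with its substitution pattern already fixed.

Step 1
Reactants: 1 1-fluoro-3,5-dimethoxybenzene; 2 propylmagnesium chloride; 3 carbon dioxide
Product: 7 2,4-dimethoxy-6-propylbenzoic acid, via (2-fluoro-4,6-dimethoxyphenyl)lithium 4 (not isolated), via 3,5-dimethoxybenzyne 5 (not isolated), via (2,4-dimethoxy-6-propylphenyl)magnesium chloride 6 (not isolated)
Conditions: n-BuLi (1.0 equiv), THF, −78 °C; then 2 (2.5 equiv), −78 → 40 °C; then CO2 gas, −20 °C → rt; aq. HCl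
Reagents that add atoms: none
Why: n-BuLi removes the most acidic ring proton of 1, the one flanked by fluorine and a methoxy group (directed ortho-lithiation), and because 1 is symmetrical either such site gives the same aryllithium 4. On warming in the presence of the Grignard reagent, 4 loses LiF to give aryne 5, whose triple bond is distorted by the sigma-withdrawing methoxy group beside it; the propyl nucleophile therefore enters at the aryne carbon remote from that methoxy, and the carbanion develops next to oxygen, stabilised inductively and by Mg–O chelation, giving 6. Arylmagnesium 6 then adds to CO2 to give the carboxylate of 7, so the C6–propyl and C1–carboxyl bonds of ring A are both made in one flask. The closest known reaction type is generation of a 3-alkoxybenzyne from a fluoroarene with an alkyllithium, regioselective carbometalation by an organolithium or Grignard reagent, and electrophilic trapping of the resulting ortho-alkoxy arylmetal. No ring is closed and no stereocentre is formed. The selectivity needed is regiochemical: the site of lithiation is secured by the combined fluorine and methoxy activation (an anion between the two methoxy groups cannot expel fluoride and would only end up as a separable fluorinated acid), the direction of addition is secured by the methoxy group adjacent to the triple bond, and adding exactly one equivalent of n-BuLi before the excess of 2 should keep butyl transfer to the aryne low.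

Step 2
Reactants: 8 olivetolic acid (2,4-dihydroxy-6-pentylbenzoic acid)
Product: 9 benzyl 2,4-dihydroxy-6-pentylbenzoate (benzyl olivetolate)
Conditions: BnBr (1.05 equiv), KHCO3, DMF, rt
Reagents that add atoms: benzyl bromide, BrCc1ccccc1
Why: Bicarbonate ionises only the carboxylic acid, and the carboxylate is benzylated by SN2 O-alkylation (carboxylate esterification) while both phenols stay protonated; room temperature avoids decarboxylation of the resorcylic acid.

Step 3
Reactants: 7 2,4-dimethoxy-6-propylbenzoic acid; 9 benzyl 2,4-dihydroxy-6-pentylbenzoate
Product: 11 benzyl 4-[(2,4-dimethoxy-6-propylbenzoyl)oxy]-2-hydroxy-6-pentylbenzoate, via mixed trifluoroacetic anhydride 10 (not isolated)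
Conditions: (CF3CO)2O, toluene, rt
Reagents that add atoms: none
Why: Trifluoroacetic anhydride turns the hindered, electron-rich acid into mixed anhydride 10, an acylium equivalent, which should acylate the free C4 hydroxyl of 9 while the C2 hydroxyl is held in a hydrogen bond to the ester carbonyl (mixed-anhydride esterification, the classical depside coupling).

Step 4
Reactants: 11 benzyl 4-[(2,4-dimethoxy-6-propylbenzoyl)oxy]-2-hydroxy-6-pentylbenzoate
Product: 12 benzyl 4-[(2,4-dimethoxy-6-propylbenzoyl)oxy]-2-methoxy-6-pentylbenzoate
Conditions: MeI, K2CO3, DMF, rt → 40 °C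
Reagents that add atoms: iodomethane, CI
Why: The chelated C2 phenol is the only acidic site left and should be O-methylated as its potassium phenoxide (Williamson ether synthesis), while the di-ortho-substituted aryl ester is too hindered to be attacked by carbonate in dry DMF.

Step 5
Reactants: 12 benzyl 4-[(2,4-dimethoxy-6-propylbenzoyl)oxy]-2-methoxy-6-pentylbenzoate
Product: 13 4-[(2,4-dimethoxy-6-propylbenzoyl)oxy]-2-methoxy-6-pentylbenzoic acid (target)
Conditions: H2 (1 atm), 10% Pd/C, EtOAc, rt
Reagents that add atoms: none
Why: Catalytic hydrogenolysis cleaves the benzylic C–O bond of the benzyl ester under neutral conditions and should leave the aryl ester, the methyl ethers and both arenes untouched.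

Compound list
1 | 1-fluoro-3,5-dimethoxybenzene | COc1cc(F)cc(OC)c1 | starting material
2 | propylmagnesium chloride | CCC[Mg]Cl | starting material
3 | carbon dioxide | O=C=O | starting material
4 | (2-fluoro-4,6-dimethoxyphenyl)lithium | [Li]c1c(F)cc(OC)cc1OC | intermediate
5 | 3,5-dimethoxybenzyne (1,2-didehydro-3,5-dimethoxybenzene) | COC1=CC(OC)=CC#C1 | intermediate
6 | (2,4-dimethoxy-6-propylphenyl)magnesium chloride | CCCc1cc(OC)cc(OC)c1[Mg]Cl | intermediate
7 | 2,4-dimethoxy-6-propylbenzoic acid | CCCc1cc(OC)cc(OC)c1C(=O)O | intermediate
8 | olivetolic acid (2,4-dihydroxy-6-pentylbenzoic acid) | CCCCCc1cc(O)cc(O)c1C(=O)O | starting material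
9 | benzyl 2,4-dihydroxy-6-pentylbenzoate | CCCCCc1cc(O)cc(O)c1C(=O)OCc1ccccc1 | intermediate
10 | 2,4-dimethoxy-6-propylbenzoic trifluoroacetic anhydride | CCCc1cc(OC)cc(OC)c1C(=O)OC(=O)C(F)(F)F | intermediate
11 | benzyl 4-[(2,4-dimethoxy-6-propylbenzoyl)oxy]-2-hydroxy-6-pentylbenzoate | CCCCCc1cc(OC(=O)c2c(CCC)cc(OC)cc2OC)cc(O)c1C(=O)OCc1ccccc1 | intermediate
12 | benzyl 4-[(2,4-dimethoxy-6-propylbenzoyl)oxy]-2-methoxy-6-pentylbenzoate | CCCCCc1cc(OC(=O)c2c(CCC)cc(OC)cc2OC)cc(OC)c1C(=O)OCc1ccccc1 | intermediate
13 | 4-[(2,4-dimethoxy-6-propylbenzoyl)oxy]-2-methoxy-6-pentylbenzoic acid | CCCCCc1cc(OC(=O)c2c(CCC)cc(OC)cc2OC)cc(OC)c1C(=O)O | target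

Total step count: 5. Longest linear sequence: 4 steps (step 1 or step 2, then steps 3, 4 and 5).

Steps most likely to fail

Step 1. The one-flask sequence may suffer from butyl instead of propyl transfer to the aryne, from attack of the arylmetal on the aryne, or from protonation of the crowded arylmagnesium before it is carboxylated. The fallback builds ring A without an aryne and sets out from propylmagnesium chloride 2. Kumada–Corriu coupling with commercial 1-bromo-3,5-dimethoxybenzene (NiCl2(dppp) catalyst, THF, reflux) should give 1,3-dimethoxy-5-propylbenzene F1. Vilsmeier–Haack formylation (POCl3, DMF) at the ring position para to one methoxy group and ortho to the other should give 2,4-dimethoxy-6-propylbenzaldehyde F2. Pinnick oxidation (NaClO2, NaH2PO4, 2-methyl-2-butene, t-BuOH/H2O) then returns to the route at acid 7.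

Step 3. Under the acidic coupling conditions the acylium equivalent may attack a ring carbon of the electron-rich resorcinol (Friedel–Crafts C-acylation) or condense with a second molecule of the acid instead of the phenol. The fallback forms the ester under basic conditions and sets out from acid 7. Oxalyl chloride with catalytic DMF in CH2Cl2 should give 2,4-dimethoxy-6-propylbenzoyl chloride F3. This is added to benzyl olivetolate 9 and K2CO3 in acetone, where the more acidic, non-chelated C4 hydroxyl is ionised and O-acylated, returning to the route at depside ester 11.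

Step 4. Alkylation of the hydrogen-bonded phenol may be slow, and prolonged exposure to base may cleave the aryl ester. The fallback installs the methyl ether before the ester is formed and sets out from benzyl olivetolate 9. Selective allylation of the free C4 hydroxyl (allyl bromide, K2CO3, acetone, rt) should give benzyl 2-hydroxy-6-pentyl-4-(prop-2-en-1-yloxy)benzoate F4. Methylation of the chelated phenol (MeI, K2CO3, DMF, 50 °C) should give benzyl 2-methoxy-6-pentyl-4-(prop-2-en-1-yloxy)benzoate F5. Deallylation (Pd(PPh3)4 catalyst, morpholine, THF, rt) should give benzyl 4-hydroxy-2-methoxy-6-pentylbenzoate F6. Trifluoroacetic anhydride coupling of this phenol with acid 7, again through mixed anhydride 10, returns to the route at 12.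

Further compounds
F1 | step 1 | 1,3-dimethoxy-5-propylbenzene | CCCc1cc(OC)cc(OC)c1
F2 | step 1 | 2,4-dimethoxy-6-propylbenzaldehyde | CCCc1cc(OC)cc(OC)c1C=O
F3 | step 3 | 2,4-dimethoxy-6-propylbenzoyl chloride | CCCc1cc(OC)cc(OC)c1C(Cl)=O
F4 | step 4 | benzyl 2-hydroxy-6-pentyl-4-(prop-2-en-1-yloxy)benzoate | CCCCCc1cc(OCC=C)cc(O)c1C(=O)OCc1ccccc1
F5 | step 4 | benzyl 2-methoxy-6-pentyl-4-(prop-2-en-1-yloxy)benzoate | CCCCCc1cc(OCC=C)cc(OC)c1C(=O)OCc1ccccc1
F6 | step 4 | benzyl 4-hydroxy-2-methoxy-6-pentylbenzoate | CCCCCc1cc(O)cc(OC)c1C(=O)OCc1ccccc1
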